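## The problem

The target is a flavone whose ring A is a fully substituted benzene. C5 to C8 each carry an oxygen, C8a carries the pyranone oxygen O1 and C4a carries C4, so all five ring A oxygens must be in place before or while ring C is made. The main difficulty is telling these oxygens apart: C5 and C6 are free hydroxyls, C7 and C8 are methyl ethers, and on ring B one ortho oxygen is free (C2') and the other is methylated (C6'). Ring B is 2,6-disubstituted, so the C2–C1' bond is hindered. This argues for bringing ring B in as part of a three-carbon cinnamyl unit, not for forming C2–C1' late. The target has no stereocentre. The only sp3 centre that appears on the way (C2 of a 2H-chromene and of a flavanone) may be racemic, because it is erased when C2=C3 is introduced. The 5,6-dihydroxy unit on an electron-rich ring is sensitive to air and base and should be unveiled last; enol ether and allylic ether intermediates are acid-sensitive. The feature that makes the plan possible is that O1 on C8a and the hydroxyl on C6 are para on ring A. They can therefore be the two carbonyl oxygens of a 1,4-benzoquinone that carries the C4–C3–C2 chain on C4a. A redox-neutral isomerisation then turns one carbonyl into the ring C ether oxygen and the other into the single free ring A phenol. The C5 methoxyl is peri to C4=O and is the one methyl ether a chelating Lewis acid removes.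

## Retrosynthesis

**18 to 17.** The O5–CH3 and O2'–CH2Ph bonds are cut last. In 17 the C5 methyl ether differs from those at C7, C8 and C6' by its peri relation to C4=O, and the benzyl ether on O2' is orthogonal to all methyl ethers. One Lewis acid step should remove both and expose the sensitive 5,6-dihydroxy array only at the end. A different protecting group on O5 would force an early differentiation of ring A and is avoided.

**17 to 16 to 15.** These are oxidation-level adjustments with no skeletal change. The C2=C3 bond of 17 is traced to the flavanone 16, and the C4 carbonyl of 16 to the methyl enol ether of the 2H-chromene 15. Carrying C4 as an enol ether means that only dehydrogenation is needed after ring closure. An unsubstituted 2H-chromene would instead need an allylic C–H oxidation at C4. The forward steps must leave the free C6 phenol and the benzyl ether alone.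

**15 to 13 (key disconnection).** The O1–C2 bond is cut and ring C opened, via the ortho-quinone methide 14, to the quinone 13. A conventional O1–C2 closure of a 2'-hydroxychalcone would need the C8a oxygen already distinguished from four other ring A oxygens. Here the distinction is carbonyl against methoxyl, and it is made by oxidation state. The precursor has no ring C and no differentiated phenol. The forward reaction needs exactly one enolisable C–H and a carbonyl next to the chain, and 13 has both.

**13 to 12.** The two carbonyls are traced to two methoxyls of a pentamethoxyphenyl ring. Of the three para pairs of ring positions, two are mirror images and the third contains the carbon-substituted position, so 12 can give only one para-quinone. The oxidant must prefer the pentamethoxy ring to the dialkoxystyrene and must not ionise the allylic methyl ether.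

**12 to 11 to 6 and 9.** The O–CH3 bond of the side chain and then the C4–C4a bond are cut. This is the convergent cut: pentamethoxybenzene 6 has one ring hydrogen, which gives the aryllithium 10, and the enal 9 offers an unhindered carbonyl carbon. Cuts at C2–C1' or C3–C4 would give partners that are harder to make and would join the halves at the hindered ring B carbon. The addition must be 1,2 and not conjugate.

**9 to 8 to 7.** The C2=C3 bond is cut by a two-carbon Wittig homologation of 8, and the benzyl ether is cut back to commercial 7. Benzyl is chosen because it survives every later step and leaves in the final step.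

**6 to 5 to 2 to 1.** Two O–CH3 bonds and one ring C–O bond are cut. Commercial 1 is methylated to 2. The fifth oxygen is introduced at a position flanked by two methoxyls by lithiation to 3, borylation to 4 and oxidation to 5. Methylation of 5 gives 6.

## Roads not taken

**Alternative 1:** Cut at C2–C1'. An aryl ester of a chromone-3-carboxylic acid, A1, would be treated with Pd(OAc)2 and PPh3. Zerovalent palladium inserts into the aryl–iodine bond and the tether delivers the aryl group to the unfunctionalised C2, giving the lactone-bridged flavone A2. Saponification and decarboxylation would then release the 2'-hydroxyl.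
- Merits: the route is convergent and uses only aromatic intermediates. The tether both protects O2' and brings the hindered 2,6-disubstituted arene to C2. The step count would probably be lower than in the chosen plan.
- Weak points: ring A enters as a 5,6,7,8-tetramethoxy unit. The end game must therefore remove the methyls on O5 and O6 and spare those on O7, O8 and O6'. The first is chelation-controlled; the second depends on a weaker neighbouring effect. Delivery to C2 makes a six-membered ring in an endo sense, with a five-membered exo closure onto C3 as competitor. The ortho-iodophenol partner is not a stock compound.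
- Comparison: on convergence and robustness of the intermediates this road is at least as good. The chosen plan sets against it that the C6 hydroxyl arrives free and no second selective demethylation is needed.

**Alternative 2:** Cut at C4–C4a. The β-aryloxycinnamic acid A3 would be activated as a mixed anhydride with (CF3CO)2O, or as the acid chloride with SnCl4. It would acylate the one free position of its pentaoxygenated ring and give the flavone A4.
- Merits: this is the shortest of the four roads. Regiochemistry cannot go wrong because only one ring position is open, and the flavone oxidation level is reached directly.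
- Weak points: A4 is again fully methylated on ring A, so the same two-site selective demethylation is needed. The activating conditions threaten the benzyl ether and the aryl vinyl ether. Closure needs the carboxyl cis to the aryloxy group.
- Comparison: this road is shorter and its key step is simple. The chosen plan has to offer in return the built-in differentiation of O6 and a key step run under mild base, not under strong acid.

**Alternative 3:** Cut at C4a–C8a, with all of ring A built from an open chain. Base (Mg(OCH3)2 or KOH) would fold the tetraketo ester A5 so that the C4a methylene attacks the ester carbon. This gives the trihydroxydimethoxyphenyl diketone A6, and cyclodehydration would then give the flavone A7.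
- Merits: it is biomimetic and makes the whole pentaoxygenated ring in one step from non-aromatic material.
- Weak points: the folding places hydroxyls at C5 and C7 and methoxyls at C6 and C8 in A7. The target needs the reverse at C6 and C7, so a methyl group would have to be moved from O6 to O7 in two further selective steps. A5 is difficult to assemble and can fold by competing aldol and pyranone-forming modes.
- Comparison: it is the most powerful in bond construction. For this oxygen pattern it is the worst matched, and the chosen plan is better in both step economy and selectivity.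

Key step: step 9

Assumption: in the (NH4)2Ce(NO3)6 oxidation both quinone oxygens are taken to come from water, so two molecules of methanol are counted as leaving.

## Route

Step 1
Reactants: 1 3,4,5-trimethoxyphenol
Product: 2 1,2,3,5-tetramethoxybenzene
Conditions: MeI, K2CO3, acetone, reflux
Reagents that add atoms: iodomethane, CI
Why: Williamson O-methylation; the phenoxide is the only nucleophile present under carbonate.

Step 2
Reactants: 2 1,2,3,5-tetramethoxybenzene
Product: 5 2,3,4,6-tetramethoxyphenol, via aryllithium 3 (not isolated), via dimethyl arylboronate 4 (not isolated)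
Conditions: n-BuLi, THF, 0 °C; B(OMe)3, −78 °C to rt; then AcOH, 30% aq H2O2, 0 °C to rt
Reagents that add atoms: hydrogen peroxide, OO (the phenolic oxygen of 5); trimethyl borate, COB(OC)OC (boron and methoxyls of intermediate 4 only)
Why: Directed ortho-metalation; the two ring hydrogens of 2 are equivalent and each lies between two methoxyls, so one aryllithium should form. Borylation and peroxide-induced 1,2-aryl shift (ipso-hydroxylation of an arylboronate) should then place the fifth oxygen.

Step 3
Reactants: 5 2,3,4,6-tetramethoxyphenol
Product: 6 pentamethoxybenzene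
Conditions: MeI, K2CO3, acetone, reflux, argon
Reagents that add atoms: iodomethane, CI
Why: Williamson O-methylation of the electron-rich phenol, run under argon because 5 is oxidisable; the product is symmetrical with one ring hydrogen.

Step 4
Reactants: 7 2-hydroxy-6-methoxybenzaldehyde
Product: 8 2-benzyloxy-6-methoxybenzaldehyde
Conditions: BnBr, K2CO3, DMF, 50 °C
Reagents that add atoms: benzyl bromide, BrCc1ccccc1
Why: Williamson benzylation of the hydrogen-bonded phenol. Benzyl should survive organolithium, hydride base, oxidant, dilute acid and hot DMSO, and it leaves with BCl3 in the last step.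

Step 5
Reactants: 8 2-benzyloxy-6-methoxybenzaldehyde
Product: 9 (E)-3-(2-benzyloxy-6-methoxyphenyl)prop-2-enal
Conditions: Ph3P=CHCHO (1.05 equiv), toluene, 85 °C
Reagents that add atoms: (triphenylphosphoranylidene)acetaldehyde, O=CC=P(c1ccccc1)(c1ccccc1)c1ccccc1
Why: Wittig olefination with a stabilised formylmethylene ylide, which should give the E-enal. Near-stoichiometric ylide limits a second homologation.

Step 6
Reactants: 6 pentamethoxybenzene; 9 (E)-3-(2-benzyloxy-6-methoxyphenyl)prop-2-enal
Product: 11 racemic (E)-3-(2-benzyloxy-6-methoxyphenyl)-1-(pentamethoxyphenyl)prop-2-en-1-ol, via pentamethoxyphenyllithium 10 (not isolated)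
Conditions: 6 (1.1 equiv), n-BuLi (1.05 equiv), THF, 0 °C; then 9, −78 to −20 °C; aq NH4Cl
Reagents that add atoms: none
Why: Directed lithiation of the single ring hydrogen, flanked by two methoxyls, then 1,2-addition of the hard aryllithium to the enal carbonyl at low temperature; this forms the C4–C4a bond. The carbinol centre is racemic and becomes sp2 in step 9.

Step 7
Reactants: 11 racemic (E)-3-(2-benzyloxy-6-methoxyphenyl)-1-(pentamethoxyphenyl)prop-2-en-1-ol
Product: 12 racemic 1-[(E)-3-(2-benzyloxy-6-methoxyphenyl)-1-methoxyprop-2-en-1-yl]-2,3,4,5,6-pentamethoxybenzene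
Conditions: MeI (3 equiv), then NaH, THF–DMF, 0 °C to rt
Reagents that add atoms: iodomethane, CI
Why: Williamson methylation of the secondary alkoxide. Iodomethane is present before the base so that alkylation outruns any base-induced 1,3-hydrogen shift, and the basic medium avoids ionisation of the doubly activated carbinol.

Step 8
Reactants: 12 racemic 1-[(E)-3-(2-benzyloxy-6-methoxyphenyl)-1-methoxyprop-2-en-1-yl]-2,3,4,5,6-pentamethoxybenzene
Product: 13 racemic 2-[(E)-3-(2-benzyloxy-6-methoxyphenyl)-1-methoxyprop-2-en-1-yl]-3,5,6-trimethoxy-1,4-benzoquinone
Conditions: (NH4)2Ce(NO3)6 (2.5 equiv), MeCN–H2O, 0 °C, short reaction time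
Reagents that add atoms: water, O (both quinone oxygens)
Why: Oxidative demethylation of a para-dimethoxyarene by tetravalent cerium (two one-electron oxidations, addition of water, loss of methanol). The pentamethoxy ring is the most easily oxidised site and by symmetry can give only one para-quinone. Low temperature and a short reaction time should spare the allylic ether.

Step 9
Reactants: 13 racemic 2-[(E)-3-(2-benzyloxy-6-methoxyphenyl)-1-methoxyprop-2-en-1-yl]-3,5,6-trimethoxy-1,4-benzoquinone
Product: 15 racemic 2-(2-benzyloxy-6-methoxyphenyl)-4,5,7,8-tetramethoxy-2H-chromen-6-ol, via ortho-quinone methide 14 (not isolated)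
Conditions: Et3N (2 equiv), degassed toluene, rt to 50 °C, argon, dark
Reagents that add atoms: none
Why: Triethylamine removes the side-chain C4–H, which is allylic, α to oxygen and vinylogous to the quinone carbonyl that becomes C6–OH; protonation on that oxygen gives the ortho-quinone methide 14 with an exocyclic C4a=C4 bond and the C8a carbonyl intact. The 1-oxatriene O=C8a–C4a=C4–C3=C2 then closes by a thermal disrotatory six-electron oxa-electrocyclisation, forming O1–C2 and ring C as a six-membered 2H-pyran; aromatisation of ring A drives it. The closest known reaction type is the base- or heat-induced isomerisation of 2-allyl- and 2-cinnamyl-1,4-benzoquinones to 2H-chromen-6-ols, as in ubiquinone to ubichromenol. C2 becomes a stereocentre with no controlling element, so 15 is racemic; the centre is erased in step 11. The step needs site selectivity in enolisation and in closure. The first is secured because every other quinone position bears a methoxyl. The second is secured because only the C8a carbonyl is conjugated with the exocyclic diene in a six-atom array. Only the methide isomer with the vinyl group cis to C8a=O can close; the other isomer should return to 13 by reversible proton transfer. The E geometry of C2=C3 keeps the aryl group on the outside of the closing termini. Exclusion of air and light protects the electron-rich chromenol.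

Step 10
Reactants: 15 racemic 2-(2-benzyloxy-6-methoxyphenyl)-4,5,7,8-tetramethoxy-2H-chromen-6-ol
Product: 16 racemic 2-(2-benzyloxy-6-methoxyphenyl)-6-hydroxy-5,7,8-trimethoxychroman-4-one
Conditions: 1 M aq HCl, THF, rt, argon
Reagents that add atoms: water, O
Why: Acid-catalysed enol ether hydrolysis: protonation at C3 gives an oxocarbenium ion at C4, water adds and methanol leaves. Aryl methyl and benzyl ethers should be inert to dilute acid at room temperature.

Step 11
Reactants: 16 racemic 2-(2-benzyloxy-6-methoxyphenyl)-6-hydroxy-5,7,8-trimethoxychroman-4-one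
Product: 17 2-(2-benzyloxy-6-methoxyphenyl)-6-hydroxy-5,7,8-trimethoxychromen-4-one
Conditions: I2 (0.1 equiv), DMSO, 120 °C, argon
Reagents that add atoms: none
Why: Iodine–DMSO dehydrogenation of a flavanone: iodination at C3 through the enol and loss of HI give C2=C3, and DMSO reoxidises HI so that catalytic iodine suffices. Ring A has no free position and the low iodine loading limits attack on ring B; the racemic C2 centre disappears here.

Step 12
Reactants: 17 2-(2-benzyloxy-6-methoxyphenyl)-6-hydroxy-5,7,8-trimethoxychromen-4-one
Product: 18 5,6-dihydroxy-2-(2-hydroxy-6-methoxyphenyl)-7,8-dimethoxychromen-4-one (5,6,2'-trihydroxy-7,8,6'-trimethoxyflavone)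
Conditions: BCl3 (6 equiv), pentamethylbenzene (3 equiv), CH2Cl2, −78 to 0 °C; then MeOH, aq HCl
Reagents that add atoms: none
Why: Lewis acid ether cleavage: BCl3 chelated between C4=O and O5 removes the peri methyl as chloromethane and cleaves the benzyl ether, with the benzyl cation trapped by pentamethylbenzene in a Friedel–Crafts alkylation. The unchelated methyl ethers on O7, O8 and O6' should survive at or below 0 °C.

## Compound list

1 | 3,4,5-trimethoxyphenol | COc1cc(O)cc(OC)c1OC | starting material
2 | 1,2,3,5-tetramethoxybenzene | COc1cc(OC)c(OC)c(OC)c1 | intermediate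
3 | 2,3,4,6-tetramethoxyphenyllithium | [Li]c1c(OC)cc(OC)c(OC)c1OC | intermediate (not isolated)
4 | dimethyl (2,3,4,6-tetramethoxyphenyl)boronate | COB(OC)c1c(OC)cc(OC)c(OC)c1OC | intermediate (not isolated)
5 | 2,3,4,6-tetramethoxyphenol | COc1cc(OC)c(OC)c(OC)c1O | intermediate
6 | pentamethoxybenzene | COc1cc(OC)c(OC)c(OC)c1OC | intermediate
7 | 2-hydroxy-6-methoxybenzaldehyde | COc1cccc(O)c1C=O | starting material
8 | 2-benzyloxy-6-methoxybenzaldehyde | COc1cccc(OCc2ccccc2)c1C=O | intermediate
9 | (E)-3-(2-benzyloxy-6-methoxyphenyl)prop-2-enal | COc1cccc(OCc2ccccc2)c1/C=C/C=O | intermediate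
10 | pentamethoxyphenyllithium | [Li]c1c(OC)c(OC)c(OC)c(OC)c1OC | intermediate (not isolated)
11 | racemic (E)-3-(2-benzyloxy-6-methoxyphenyl)-1-(pentamethoxyphenyl)prop-2-en-1-ol | COc1cccc(OCc2ccccc2)c1/C=C/C(O)c1c(OC)c(OC)c(OC)c(OC)c1OC | intermediate
12 | racemic 1-[(E)-3-(2-benzyloxy-6-methoxyphenyl)-1-methoxyprop-2-en-1-yl]-2,3,4,5,6-pentamethoxybenzene | COc1cccc(OCc2ccccc2)c1/C=C/C(OC)c1c(OC)c(OC)c(OC)c(OC)c1OC | intermediate
13 | racemic 2-[(E)-3-(2-benzyloxy-6-methoxyphenyl)-1-methoxyprop-2-en-1-yl]-3,5,6-trimethoxy-1,4-benzoquinone | COC1=C(OC)C(=O)C(C(OC)/C=C/c2c(OC)cccc2OCc2ccccc2)=C(OC)C1=O | intermediate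
14 | 6-[(2E)-3-(2-benzyloxy-6-methoxyphenyl)-1-methoxyprop-2-en-1-ylidene]-4-hydroxy-2,3,5-trimethoxycyclohexa-2,4-dien-1-one (ortho-quinone methide, vinyl group cis to the ring carbonyl) | COc1cccc(OCc2ccccc2)c1/C=C/C(OC)=C1\C(=O)C(OC)=C(OC)C(O)=C1OC | intermediate (not isolated)
15 | racemic 2-(2-benzyloxy-6-methoxyphenyl)-4,5,7,8-tetramethoxy-2H-chromen-6-ol | COC1=CC(c2c(OC)cccc2OCc2ccccc2)Oc2c(OC)c(OC)c(O)c(OC)c12 | intermediate
16 | racemic 2-(2-benzyloxy-6-methoxyphenyl)-6-hydroxy-5,7,8-trimethoxychroman-4-one | COc1cccc(OCc2ccccc2)c1C1CC(=O)c2c(OC)c(O)c(OC)c(OC)c2O1 | intermediate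
17 | 2-(2-benzyloxy-6-methoxyphenyl)-6-hydroxy-5,7,8-trimethoxychromen-4-one | COc1cccc(OCc2ccccc2)c1-c1cc(=O)c2c(OC)c(O)c(OC)c(OC)c2o1 | intermediate
18 | 5,6-dihydroxy-2-(2-hydroxy-6-methoxyphenyl)-7,8-dimethoxychromen-4-one (5,6,2'-trihydroxy-7,8,6'-trimethoxyflavone) | COc1cccc(O)c1-c1cc(=O)c2c(O)c(O)c(OC)c(OC)c2o1 | target

## Step count and risk

Total: 12 steps. Longest linear sequence: 10 steps (steps 1 to 3 and 6 to 12, from 1); the ring B branch is steps 4 and 5.

**Step 9 (key step).** The most likely failure is that enolisation stalls or that the methide is drained by other processes before it closes. These are electron exchange between the quinone 13 and the easily oxidised product 15, and amine attack on the vinylogous ester positions of the methoxyquinone. The closure itself is sterically loaded by the 2,6-disubstituted aryl group at the terminus. Fallback, from 11 and back at 16: this gives up the electrocyclisation but keeps the quinone logic for differentiating O6. Oxidation of 11 with MnO2 should give the chalcone (E)-3-(2-benzyloxy-6-methoxyphenyl)-1-(pentamethoxyphenyl)prop-2-en-1-one F1. Oxidation with (NH4)2Ce(NO3)6 should give the acylquinone 2-[(E)-3-(2-benzyloxy-6-methoxyphenyl)prop-2-enoyl]-3,5,6-trimethoxy-1,4-benzoquinone F2. Reduction with Na2S2O4 should give the hydroquinone chalcone (E)-3-(2-benzyloxy-6-methoxyphenyl)-1-(2,5-dihydroxy-3,4,6-trimethoxyphenyl)prop-2-en-1-one F3. Its hydroxyl ortho to the carbonyl should close by oxa-Michael addition (NaOAc, EtOH, reflux) to 16.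

**Step 8.** The most likely failure is ionisation of the allylic, benzylic methyl ether in the acidic aqueous oxidant (solvolysis or allylic transposition) before the ring is oxidised. Competing oxidation of the dialkoxystyrene and demethylation to an ortho-quinone are further risks. Fallback, from 5 and back at 13: the quinone is released from a para-methoxyphenol with a neutral oxidant. Silylation of 5 (i-Pr3SiCl, imidazole) should give triisopropyl(2,3,4,6-tetramethoxyphenoxy)silane F4. Lithiation of its one ring hydrogen with n-BuLi and addition to 9 should give racemic (E)-3-(2-benzyloxy-6-methoxyphenyl)-1-[2,4,5,6-tetramethoxy-3-(triisopropylsilyloxy)phenyl]prop-2-en-1-ol F5. Methylation (NaH, MeI) should give racemic {3-[(E)-3-(2-benzyloxy-6-methoxyphenyl)-1-methoxyprop-2-en-1-yl]-2,4,5,6-tetramethoxyphenoxy}triisopropylsilane F6. Treatment with n-Bu4NF should free racemic 3-[(E)-3-(2-benzyloxy-6-methoxyphenyl)-1-methoxyprop-2-en-1-yl]-2,4,5,6-tetramethoxyphenol F7. PhI(OAc)2 in aqueous MeCN should oxidise F7 across the hydroxyl and the para methoxyl to 13.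

**Step 11.** The most likely failure is electrophilic iodination of the resorcinol-type ring B, or oxidative degradation of the para-alkoxyphenol of ring A in hot iodine–DMSO. Ring opening by retro-oxa-Michael reaction could feed the degradation. Fallback, from 16 and back at 18: the phenol is masked and the oxidant changed. Benzylation (BnBr, K2CO3) should give racemic 6-benzyloxy-2-(2-benzyloxy-6-methoxyphenyl)-5,7,8-trimethoxychroman-4-one F10. Dehydrogenation with DDQ in refluxing dioxane should give 6-benzyloxy-2-(2-benzyloxy-6-methoxyphenyl)-5,7,8-trimethoxychromen-4-one F11. BCl3 with pentamethylbenzene should then remove both benzyl groups and the C5 methyl to give 18.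

**Step 5.** The most likely failure is a second homologation of the enal product by the ylide, made worse because the hindered, electron-rich aldehyde 8 reacts slowly. Fallback, from 8 and back at 9: Horner–Wadsworth–Emmons reaction with triethyl phosphonoacetate and NaH should give ethyl (E)-3-(2-benzyloxy-6-methoxyphenyl)prop-2-enoate F8. Reduction with i-Bu2AlH should give (E)-3-(2-benzyloxy-6-methoxyphenyl)prop-2-en-1-ol F9, and MnO2 should oxidise F9 to 9.

**Step 12.** The most likely failure is over-demethylation at O7, assisted by the boron chelate on O5 and O6, or C-benzylation of an electron-rich ring if the scavenger is outrun. Fallback, from 17 and back at 18: the two cleavages are separated. Hydrogenolysis (H2, 10% Pd on carbon, EtOAc–MeOH) should give 6-hydroxy-2-(2-hydroxy-6-methoxyphenyl)-5,7,8-trimethoxychromen-4-one F12. AlCl3 in MeCN should then remove only the chelated C5 methyl to give 18.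

## Further compounds

F1 | step 9 | (E)-3-(2-benzyloxy-6-methoxyphenyl)-1-(pentamethoxyphenyl)prop-2-en-1-one | COc1cccc(OCc2ccccc2)c1/C=C/C(=O)c1c(OC)c(OC)c(OC)c(OC)c1OC
F2 | step 9 | 2-[(E)-3-(2-benzyloxy-6-methoxyphenyl)prop-2-enoyl]-3,5,6-trimethoxy-1,4-benzoquinone | COC1=C(OC)C(=O)C(C(=O)/C=C/c2c(OC)cccc2OCc2ccccc2)=C(OC)C1=O
F3 | step 9 | (E)-3-(2-benzyloxy-6-methoxyphenyl)-1-(2,5-dihydroxy-3,4,6-trimethoxyphenyl)prop-2-en-1-one | COc1cccc(OCc2ccccc2)c1/C=C/C(=O)c1c(O)c(OC)c(OC)c(O)c1OC
F4 | step 8 | triisopropyl(2,3,4,6-tetramethoxyphenoxy)silane | COc1cc(OC)c(OC)c(OC)c1O[Si](C(C)C)(C(C)C)C(C)C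
F5 | step 8 | racemic (E)-3-(2-benzyloxy-6-methoxyphenyl)-1-[2,4,5,6-tetramethoxy-3-(triisopropylsilyloxy)phenyl]prop-2-en-1-ol | COc1cccc(OCc2ccccc2)c1/C=C/C(O)c1c(OC)c(O[Si](C(C)C)(C(C)C)C(C)C)c(OC)c(OC)c1OC
F6 | step 8 | racemic {3-[(E)-3-(2-benzyloxy-6-methoxyphenyl)-1-methoxyprop-2-en-1-yl]-2,4,5,6-tetramethoxyphenoxy}triisopropylsilane | COc1cccc(OCc2ccccc2)c1/C=C/C(OC)c1c(OC)c(O[Si](C(C)C)(C(C)C)C(C)C)c(OC)c(OC)c1OC
F7 | step 8 | racemic 3-[(E)-3-(2-benzyloxy-6-methoxyphenyl)-1-methoxyprop-2-en-1-yl]-2,4,5,6-tetramethoxyphenol | COc1cccc(OCc2ccccc2)c1/C=C/C(OC)c1c(OC)c(O)c(OC)c(OC)c1OC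
F8 | step 5 | ethyl (E)-3-(2-benzyloxy-6-methoxyphenyl)prop-2-enoate | CCOC(=O)/C=C/c1c(OC)cccc1OCc1ccccc1
F9 | step 5 | (E)-3-(2-benzyloxy-6-methoxyphenyl)prop-2-en-1-ol | COc1cccc(OCc2ccccc2)c1/C=C/CO
F10 | step 11 | racemic 6-benzyloxy-2-(2-benzyloxy-6-methoxyphenyl)-5,7,8-trimethoxychroman-4-one | COc1cccc(OCc2ccccc2)c1C1CC(=O)c2c(OC)c(OCc3ccccc3)c(OC)c(OC)c2O1
F11 | step 11 | 6-benzyloxy-2-(2-benzyloxy-6-methoxyphenyl)-5,7,8-trimethoxychromen-4-one | COc1cccc(OCc2ccccc2)c1-c1cc(=O)c2c(OC)c(OCc3ccccc3)c(OC)c(OC)c2o1
F12 | step 12 | 6-hydroxy-2-(2-hydroxy-6-methoxyphenyl)-5,7,8-trimethoxychromen-4-one | COc1cccc(O)c1-c1cc(=O)c2c(OC)c(O)c(OC)c(OC)c2o1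
A1 | alternative 1 | 2-iodo-3-methoxyphenyl 5,6,7,8-tetramethoxy-4-oxo-4H-chromene-3-carboxylate | COc1cccc(OC(=O)c2coc3c(OC)c(OC)c(OC)c(OC)c3c2=O)c1I
A2 | alternative 1 | 1,8,9,10,11-pentamethoxy-6H,7H-chromeno[4,3-b]chromene-6,7-dione | COc1cccc2OC(=O)c3c(-c12)oc1c(OC)c(OC)c(OC)c(OC)c1c3=O
A3 | alternative 2 | (Z)-3-(2-benzyloxy-6-methoxyphenyl)-3-(2,3,4,5-tetramethoxyphenoxy)prop-2-enoic acid | COc1cccc(OCc2ccccc2)c1/C(Oc1cc(OC)c(OC)c(OC)c1OC)=C/C(=O)O
A4 | alternative 2 | 2-(2-benzyloxy-6-methoxyphenyl)-5,6,7,8-tetramethoxychromen-4-one | COc1cccc(OCc2ccccc2)c1-c1cc(=O)c2c(OC)c(OC)c(OC)c(OC)c2o1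
A5 | alternative 3 | methyl 9-(2-benzyloxy-6-methoxyphenyl)-2,4-dimethoxy-3,5,7,9-tetraoxononanoate | COC(=O)C(OC)C(=O)C(OC)C(=O)CC(=O)CC(=O)c1c(OC)cccc1OCc1ccccc1
A6 | alternative 3 | 1-(2-benzyloxy-6-methoxyphenyl)-3-(2,4,6-trihydroxy-3,5-dimethoxyphenyl)propane-1,3-dione | COc1c(O)c(OC)c(O)c(C(=O)CC(=O)c2c(OC)cccc2OCc2ccccc2)c1O
A7 | alternative 3 | 2-(2-benzyloxy-6-methoxyphenyl)-5,7-dihydroxy-6,8-dimethoxychromen-4-one | COc1cccc(OCc2ccccc2)c1-c1cc(=O)c2c(O)c(OC)c(O)c(OC)c2o1
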